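**Plan**

- Retrosynthesis: the two gallate esters and all benzyl ethers are cut first, then the lower pyran (ring F) at C4–C4a, then the lower aryl ether O1–C2, then the interflavan bond C4(upper)–C8(lower). This leads back to an epicatechin C4 cation equivalent and a plain phloroglucinol diether (ring D).
- Forward: (−)-epicatechin → benzyl ethers → C4 oxidation → upper gallate → ring D attached at C4 by Friedel–Crafts arylation → the ring E/C2/C3 piece joined to the ring D phenol as a 2,3-epoxy ether → ring F closed → lower gallate → hydrogenolysis.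
- Enabling feature: ring D is a phloroglucinol ring, so C4a lies ortho to O1, ortho to C5–O and para to C7–O, and C4 is the neighbour of the oxygen-bearing C3. An O1-tethered terminal oxirane spanning C3 and C4 is therefore opened at C4 by C4a; this closes ring F, frees the C3 hydroxyl with its configuration and, because C4a is the only free carbon ortho to O1, fixes the 4→8 linkage.
- Stereochemistry: upper C2 and C3 come from (−)-epicatechin; upper C4 (β) from arene attack trans to the 3-O-acyl group; lower C3 from a Sharpless kinetic resolution; lower C2 from Mitsunobu inversion of the same epoxy alcohol.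

Key step: step 8

Remark: the target is read as (−)-epicatechin 3-O-gallate-(4β→8)-(−)-epigallocatechin 3-O-gallate (upper unit 2R,3R,4R with rings A, C, B; lower unit 2R,3R with rings D, F, E); 3,4,5-tris(benzyloxy)benzoic acid, 3,5-bis(benzyloxy)phenol and 3,4,5-tris(benzyloxy)benzaldehyde are taken as purchasable.

**Route**

Step 1
Reactants: 1 (−)-epicatechin
Product: 2 5,7,3',4'-tetra-O-benzyl-(−)-epicatechin
Conditions: BnBr (4.4 equiv), K2CO3, DMF, 0 °C to rt
Reagents that add atoms: benzyl bromide, BrCc1ccccc1
Why: Williamson ether synthesis in which K2CO3 deprotonates only the four phenols, so the secondary C3 hydroxyl stays free and the mild base should leave the C2 and C3 stereocenters of 1 untouched.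

Step 2
Reactants: 2 5,7,3',4'-tetra-O-benzyl-(−)-epicatechin
Product: 3 4β-(2-ethoxyethoxy)-5,7,3',4'-tetra-O-benzylepicatechin
Conditions: DDQ (2 equiv), 2-ethoxyethanol (5 equiv), CH2Cl2, rt
Reagents that add atoms: 2-ethoxyethanol, CCOCCO
Why: Benzylic oxidation by hydride abstraction with DDQ should give the C4 cation stabilized by the 5,7-dioxygenated ring A, which the alcohol traps from the β face, trans to the axial C3 hydroxyl, so that C4 carries a leaving group for step 4.

Step 3
Reactants: 3 4β-(2-ethoxyethoxy)-5,7,3',4'-tetra-O-benzylepicatechin; 4 3,4,5-tris(benzyloxy)benzoic acid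
Product: 5 4β-(2-ethoxyethoxy)-5,7,3',4'-tetra-O-benzyl-3-O-[3,4,5-tris(benzyloxy)benzoyl]epicatechin
Conditions: DCC, DMAP, CH2Cl2, rt
Reagents that add atoms: none
Why: Steglich esterification of the only free hydroxyl, done now so that the acyl group can shield the α face of C4 in step 4 and so that each gallate is introduced on a single free hydroxyl.

Step 4
Reactants: 5 4β-(2-ethoxyethoxy)-5,7,3',4'-tetra-O-benzyl-3-O-[3,4,5-tris(benzyloxy)benzoyl]epicatechin; 6 3,5-bis(benzyloxy)phenol (4 equiv)
Product: 7 4β-[2-hydroxy-4,6-bis(benzyloxy)phenyl]-5,7,3',4'-tetra-O-benzyl-3-O-[3,4,5-tris(benzyloxy)benzoyl]epicatechin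
Conditions: TMSOTf (0.2 equiv), CH2Cl2, −78 to −40 °C, then Et3N
Reagents that add atoms: none
Why: Friedel–Crafts arylation by a Lewis-acid-generated flavan-4-yl cation, as in interflavan coupling and phloroglucinol-adduct formation; the 3-O-acyl group on the α face (able to bridge C4 as an acyloxonium ion) should send the arene to the β face so that the new C4 stereocenter is 3,4-trans, and the excess phenol should react at one of its two equivalent carbons between the hydroxyl and a benzyloxy group (less hindered than the carbon flanked by two benzyloxy groups), which places the free hydroxyl ortho to the new bond.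

Step 5
Reactants: 8 3,4,5-tris(benzyloxy)benzaldehyde
Product: 9 racemic 1-[3,4,5-tris(benzyloxy)phenyl]prop-2-en-1-ol
Conditions: vinylmagnesium bromide, THF, −78 to 0 °C, then sat. aq. NH4Cl
Reagents that add atoms: vinylmagnesium bromide, C=C[Mg]Br
Why: Grignard 1,2-addition to an aromatic aldehyde gives the racemic aryl vinyl carbinol, whose stereocenter is sorted out in step 6.

Step 6
Reactants: 9 racemic 1-[3,4,5-tris(benzyloxy)phenyl]prop-2-en-1-ol
Product: 10 (S)-[(R)-oxiran-2-yl][3,4,5-tris(benzyloxy)phenyl]methanol (erythro)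
Conditions: Ti(OiPr)4 (15 mol %), L-(+)-DIPT (20 mol %), TBHP (0.45 equiv), 4 Å MS, CH2Cl2, −20 °C
Reagents that add atoms: tert-butyl hydroperoxide, CC(C)(C)OO
Why: Sharpless kinetic resolution in which the titanium tartrate catalyst from L-(+)-DIPT should epoxidize the (R)-enantiomer of 9 much faster and with erythro selectivity, so the catalyst sets both the carbinol and the oxirane stereocenters of 10 (the carbinol descriptor becomes S only because oxiranyl outranks aryl), while the (S)-alcohol stays unreacted and is removed by chromatography.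

Step 7
Reactants: 7 4β-[2-hydroxy-4,6-bis(benzyloxy)phenyl]-5,7,3',4'-tetra-O-benzyl-3-O-[3,4,5-tris(benzyloxy)benzoyl]epicatechin; 10 (S)-[(R)-oxiran-2-yl][3,4,5-tris(benzyloxy)phenyl]methanol (1.5 equiv)
Product: 11 ring D aryl ether of 7 with the (R)-[(R)-oxiran-2-yl][3,4,5-tris(benzyloxy)phenyl]methyl group on the phenol oxygen (threo epoxy ether)
Conditions: PPh3, DIAD, toluene, 0 °C to rt
Reagents that add atoms: none
Why: Mitsunobu etherification of a phenol with a secondary benzylic alcohol, in which SN2 displacement of the alkoxyphosphonium ion inverts the carbinol center from S to R and so turns the erythro epoxy alcohol into the threo epoxy ether needed for a 2,3-cis flavan, the neighbouring oxirane disfavouring ionization at the benzylic carbon.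

Step 8
Reactants: 11 threo epoxy ether
Product: 12 5,7,3',4'-tetra-O-benzyl-3-O-[3,4,5-tris(benzyloxy)benzoyl]epicatechin-(4β→8)-5,7,3',4',5'-penta-O-benzylepigallocatechin (lower 3-OH free)
Conditions: AuCl3 (5 mol %), AgOTf (15 mol %), ClCH2CH2Cl, 0 °C to rt
Reagents that add atoms: none
Why: Cationic trivalent gold should bind the oxirane oxygen of 11, and the ring D carbon that lies ortho to the ether oxygen, ortho to one benzyloxy group and para to the other then attacks the terminal CH2 (the future C4) in an SN2-like Friedel–Crafts alkylation, after which rearomatization and proton transfer to the C3 alkoxide give 12 and return the catalyst. The closest known reaction type is the gold- or Lewis-acid-catalysed cycloalkylation of aryl 2,3-epoxypropyl ethers to chroman-3-ols, which has been applied to 1-aryl-1-aryloxy-2,3-epoxypropanes to make catechin-type flavan-3-ols. Ring F closes in the 6-endo mode with respect to the oxirane (attack at the distal carbon) in preference to the 5-exo closure at C3 that would give a dihydrobenzofuran, because C4 is primary and unhindered whereas C3 is secondary and deactivated by the adjacent C2–O bond. No new stereocenter is formed: the C3–O bond is never broken, so the R oxirane carbon becomes the 3R carbinol and, with C2 untouched, the 2,3-cis relationship follows from the threo configuration of 11. The step needs site selectivity and chemoselectivity: the O1 tether can reach only the one free ortho carbon (the other free ring D carbon is para to the ether oxygen), so the 4→8 connectivity cannot be lost, and a low loading of a non-protic Lewis acid at or below room temperature is chosen so that the benzylic C2–O bond and the acid-labile interflavan bond are not ionized.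

Step 9
Reactants: 12 dimer with free lower 3-OH; 4 3,4,5-tris(benzyloxy)benzoic acid
Product: 13 5,7,3',4'-tetra-O-benzyl-3-O-[3,4,5-tris(benzyloxy)benzoyl]epicatechin-(4β→8)-5,7,3',4',5'-penta-O-benzyl-3-O-[3,4,5-tris(benzyloxy)benzoyl]epigallocatechin
Conditions: DCC, DMAP, CH2Cl2, rt
Reagents that add atoms: none
Why: Steglich esterification of the single free (axial) C3 hydroxyl of ring F released in step 8, with no stereocenter touched.

Step 10
Reactants: 13 fully protected dimer digallate
Product: 14 (−)-epicatechin 3-O-gallate-(4β→8)-(−)-epigallocatechin 3-O-gallate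
Conditions: H2 (1 atm), Pd(OH)2/C, THF/MeOH/H2O, rt
Reagents that add atoms: none
Why: Catalytic hydrogenolysis over Pearlman's catalyst should remove all fifteen benzyl ethers in one operation under neutral conditions, which the two aryl esters, the ring C2–O1 bonds and the interflavan bond are expected to survive, as is usual for benzyl-protected procyanidin gallates.

**Compound list**

1 | (−)-epicatechin | O[C@@H]1Cc2c(O)cc(O)cc2O[C@@H]1c1ccc(O)c(O)c1 | starting material
2 | 5,7,3',4'-tetra-O-benzyl-(−)-epicatechin | O[C@@H]1Cc2c(OCc3ccccc3)cc(OCc3ccccc3)cc2O[C@@H]1c1ccc(OCc2ccccc2)c(OCc2ccccc2)c1 | intermediate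
3 | 4β-(2-ethoxyethoxy)-5,7,3',4'-tetra-O-benzylepicatechin (2,3-cis, 3,4-trans) | O[C@@H]1[C@@H](OCCOCC)c2c(OCc3ccccc3)cc(OCc3ccccc3)cc2O[C@@H]1c1ccc(OCc2ccccc2)c(OCc2ccccc2)c1 | intermediate
4 | 3,4,5-tris(benzyloxy)benzoic acid | OC(=O)c1cc(OCc2ccccc2)c(OCc2ccccc2)c(OCc2ccccc2)c1 | starting material
5 | 4β-(2-ethoxyethoxy)-5,7,3',4'-tetra-O-benzyl-3-O-[3,4,5-tris(benzyloxy)benzoyl]epicatechin | O=C(O[C@@H]1[C@@H](OCCOCC)c2c(OCc3ccccc3)cc(OCc3ccccc3)cc2O[C@@H]1c1ccc(OCc2ccccc2)c(OCc2ccccc2)c1)c1cc(OCc2ccccc2)c(OCc2ccccc2)c(OCc2ccccc2)c1 | intermediate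
6 | 3,5-bis(benzyloxy)phenol | Oc1cc(OCc2ccccc2)cc(OCc2ccccc2)c1 | starting material
7 | 4β-[2-hydroxy-4,6-bis(benzyloxy)phenyl]-5,7,3',4'-tetra-O-benzyl-3-O-[3,4,5-tris(benzyloxy)benzoyl]epicatechin | O=C(O[C@@H]1[C@@H](c2c(O)cc(OCc3ccccc3)cc2OCc2ccccc2)c2c(OCc3ccccc3)cc(OCc3ccccc3)cc2O[C@@H]1c1ccc(OCc2ccccc2)c(OCc2ccccc2)c1)c1cc(OCc2ccccc2)c(OCc2ccccc2)c(OCc2ccccc2)c1 | intermediate
8 | 3,4,5-tris(benzyloxy)benzaldehyde | O=Cc1cc(OCc2ccccc2)c(OCc2ccccc2)c(OCc2ccccc2)c1 | starting material
9 | racemic 1-[3,4,5-tris(benzyloxy)phenyl]prop-2-en-1-ol | OC(C=C)c1cc(OCc2ccccc2)c(OCc2ccccc2)c(OCc2ccccc2)c1 | intermediate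
10 | (S)-[(R)-oxiran-2-yl][3,4,5-tris(benzyloxy)phenyl]methanol | O[C@H]([C@H]1CO1)c1cc(OCc2ccccc2)c(OCc2ccccc2)c(OCc2ccccc2)c1 | intermediate
11 | ether of the ring D phenol of 7 with the (R)-[(R)-oxiran-2-yl][3,4,5-tris(benzyloxy)phenyl]methyl group | O=C(O[C@@H]1[C@@H](c2c(O[C@@H]([C@H]3CO3)c3cc(OCc4ccccc4)c(OCc4ccccc4)c(OCc4ccccc4)c3)cc(OCc3ccccc3)cc2OCc2ccccc2)c2c(OCc3ccccc3)cc(OCc3ccccc3)cc2O[C@@H]1c1ccc(OCc2ccccc2)c(OCc2ccccc2)c1)c1cc(OCc2ccccc2)c(OCc2ccccc2)c(OCc2ccccc2)c1 | intermediate
12 | 5,7,3',4'-tetra-O-benzyl-3-O-[3,4,5-tris(benzyloxy)benzoyl]epicatechin-(4β→8)-5,7,3',4',5'-penta-O-benzylepigallocatechin | O=C(O[C@@H]1[C@@H](c2c(OCc3ccccc3)cc(OCc3ccccc3)c3c2O[C@H](c2cc(OCc4ccccc4)c(OCc4ccccc4)c(OCc4ccccc4)c2)[C@H](O)C3)c2c(OCc3ccccc3)cc(OCc3ccccc3)cc2O[C@@H]1c1ccc(OCc2ccccc2)c(OCc2ccccc2)c1)c1cc(OCc2ccccc2)c(OCc2ccccc2)c(OCc2ccccc2)c1 | intermediate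
13 | 5,7,3',4'-tetra-O-benzyl-3-O-[3,4,5-tris(benzyloxy)benzoyl]epicatechin-(4β→8)-5,7,3',4',5'-penta-O-benzyl-3-O-[3,4,5-tris(benzyloxy)benzoyl]epigallocatechin | O=C(O[C@@H]1[C@@H](c2c(OCc3ccccc3)cc(OCc3ccccc3)c3c2O[C@H](c2cc(OCc4ccccc4)c(OCc4ccccc4)c(OCc4ccccc4)c2)[C@H](OC(=O)c2cc(OCc4ccccc4)c(OCc4ccccc4)c(OCc4ccccc4)c2)C3)c2c(OCc3ccccc3)cc(OCc3ccccc3)cc2O[C@@H]1c1ccc(OCc2ccccc2)c(OCc2ccccc2)c1)c1cc(OCc2ccccc2)c(OCc2ccccc2)c(OCc2ccccc2)c1 | intermediate
14 | (−)-epicatechin 3-O-gallate-(4β→8)-(−)-epigallocatechin 3-O-gallate | O=C(O[C@@H]1[C@@H](c2c(O)cc(O)c3c2O[C@H](c2cc(O)c(O)c(O)c2)[C@H](OC(=O)c2cc(O)c(O)c(O)c2)C3)c2c(O)cc(O)cc2O[C@@H]1c1ccc(O)c(O)c1)c1cc(O)c(O)c(O)c1 | target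

**Step count and risks**

Total step count: 10. Longest linear sequence: 8 steps (steps 1, 2, 3, 4, 7, 8, 9, 10); steps 5 and 6 form the side branch.

Step 8 (key ring closure). What may go wrong is acid-induced loss of the interflavan bond (protonation of ring D at the carbon that carries the upper unit), ionization of the benzylic C2–O bond with loss of configuration, closure in the 5-exo mode, or a closure too slow next to the bulky C8 substituent. Fallback: ring F is not closed on the dimer and the lower unit is taken from the chiral pool. The fallback sets out from 5. Purchased (−)-epigallocatechin F1 is benzylated (BnBr, K2CO3, DMF) to 5,7,3',4',5'-penta-O-benzyl-(−)-epigallocatechin F2. An excess of F2 is then coupled with 5 (TMSOTf, CH2Cl2, −78 °C), where C8 of F2 is the more accessible nucleophilic carbon and attack is again trans to the 3-O-acyl group. This gives 12, and the route continues with step 9.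

Step 7 (Mitsunobu etherification). What may go wrong is a sluggish SN2 reaction at the hindered phenoxide of 7, or partial ionization of the alkoxyphosphonium ion at the electron-rich benzylic carbon with loss of configuration at the future C2. Fallback: the ether is made on the unhindered phenol, before the interflavan bond. It sets out from 6 and 10 (PPh3, DIAD, toluene) and gives the simple threo epoxy ether (R)-2-{(R)-[3,5-bis(benzyloxy)phenoxy][3,4,5-tris(benzyloxy)phenyl]methyl}oxirane F3. F3 is the direct substrate type of the known cycloalkylation and has two equivalent ortho carbons; AuCl3/AgOTf in ClCH2CH2Cl should convert it into penta-O-benzyl-(−)-epigallocatechin F2. Coupling of F2 with 5 (TMSOTf, CH2Cl2, −78 °C) comes back to the route at 12.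

Step 4 (arylation of C4 by the phenol). What may go wrong is poor regiocontrol (attack at the carbon para to the hydroxyl, which would lead to a 4→6 linkage) and double arylation of the phenol. Fallback: ring D is introduced as part of a finished flavan, in which the regiochemistry of the coupling is the known preference for C8. It sets out from 5, which is coupled with penta-O-benzyl-(−)-epigallocatechin F2, prepared as in either fallback above, under TMSOTf in CH2Cl2 at −78 °C. It comes back to the route at 12.

Further compounds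
F1 | step 8 | (−)-epigallocatechin (purchased) | O[C@@H]1Cc2c(O)cc(O)cc2O[C@@H]1c1cc(O)c(O)c(O)c1
F2 | step 8 | 5,7,3',4',5'-penta-O-benzyl-(−)-epigallocatechin | O[C@@H]1Cc2c(OCc3ccccc3)cc(OCc3ccccc3)cc2O[C@@H]1c1cc(OCc2ccccc2)c(OCc2ccccc2)c(OCc2ccccc2)c1
F3 | step 7 | (R)-2-{(R)-[3,5-bis(benzyloxy)phenoxy][3,4,5-tris(benzyloxy)phenyl]methyl}oxirane | O([C@@H]([C@H]1CO1)c1cc(OCc2ccccc2)c(OCc2ccccc2)c(OCc2ccccc2)c1)c1cc(OCc2ccccc2)cc(OCc2ccccc2)c1
F0 | step 4 | none | none
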